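Readings and results stem from a simulated flask with constants of no real substance; scatter was added.

No coupling partner can go into a target and still stand at its charge. The question for this row of flasks is whether that loss of partner shows in the target.

| setting | winter | dusk | north-east | north | north-west |
|---|---|---|---|---|---|
| starting material | 0.013 M | 0.065 M | 0.015 M | 0.030 M | 0.060 M |
| coupling partner | 0.228 M | 0.228 M | 0.228 M | 0.228 M | 0.228 M |
| remark | run made earlier | run made earlier |  |  |  |
| time |  |  | 3.0 h | 3.0 h | 3.0 h |

| run | time / min | target / % | starting material / % |
|---|---|---|---|
| winter | 12.0 | 12.2 | 72.3 |
| winter | 30.0 | 24.5 | 45.7 |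
| winter | 60.0 | 35.5 | 21.8 |
| winter | 90.0 | 41.8 | 11.7 |
| dusk | 25.0 | 22.4 | 53.8 |
| dusk | 50.0 | 32.0 | 28.2 |
| dusk | 60.0 | 35.2 | 22.3 |
| dusk | 90.0 | 38.9 | 10.5 |

(scatter of a reading: 1 percentage point)

- the numbers in the tables scatter with a standard deviation of 1 percentage point
- "hardly changes" means that all values lie within two and a half points (for a concentration: within two and a half percent of the largest)

* amount of target at the end, in percent of the starting material charged for north-east, north, north-west, in this order
* how that number moves from the first to the last of them (hardly changes / falls all the way / rises, then falls / falls, then rises / rises all the way)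

Call the drawdown the ratio c(starting material)/c(coupling partner) at the charge: the fraction of the partner that a one-to-one coupling takes at full conversion, with the starting material as limiting reagent. It is 0.0570 in winter and 0.285 in dusk, and 0.0658, 0.132 and 0.263 along the row, so the earlier runs bracket it.

The first chemist holds that drawdown does not matter. At 60.0 min, winter shows 35.5% of target and dusk 35.2%, although dusk has the larger drawdown.

The second chemist answers that the target step consumes partner, so the target's share of converted material should follow the mean partner, which is the charge less half the drawdown. From north-east to north-west that costs 4.7 percentage points, a clear fall.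

My own reckoning measures the effect instead. Pooling the last two readings, target per starting material consumed is 46.4% in winter and 44.3% in dusk. That gives a drawdown penalty, the share lost per unit of drawdown, of 0.0924, a reading that carries their scatter. Across the row it predicts a fall of 1.8 points, smaller than the second chemist's.

The asked time is twice the last winter reading, so first-order decay leaves about 1.37% of the starting material. My row is therefore 45.7%, 45.1% and 43.9%, inside the margin of "hardly changes".

The forecast, on the first chemist's side, gave 45%, 45% and 45%, hardly changes, holding that “target and side product form in parallel”.

The flask gives 46.6%, 45.9% and 44.3%, hardly changes.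

    starting material ⇌ tight pair (K = 0.0670, k = 4.60 × 10⁻⁴ s⁻¹)
    tight pair ⇌ loose pair (K = 8.70, k = 0.0650 s⁻¹)
    coupling partner + tight pair → target (k = 0.230 M⁻¹ s⁻¹)
    coupling partner + loose pair → isomer of the product (k = 0.240 M⁻¹ s⁻¹)
    loose pair → decomposed reagent (k = 6.20 × 10⁻⁴ s⁻¹)

The first chemist takes the verdict, while the second keeps the direction: the row falls by 2.3 points, less than she claimed. At the charge in north-east, the partner captures the tight pair at 0.0524 s⁻¹, against 0.065 s⁻¹ for the forward step to the loose pair alone, so the two are of like size, at a ratio of 0.807. In north-west at 3.00 h, with the partner at 74% of its charge and 0.97% of the starting material left, capture stands at 0.0389 s⁻¹, a ratio of 0.598. Applying the penalty from north-east to north, with drawdown 0.132, gives 46.0%, and north holds 45.9%.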